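**Strategy**

Everything rests on cutting the dihydropyran ring (ring B: O1, C2, C3, C4, C4a, C8a) of the chroman at C3–C4 and O1–C2. O1, C8a, C4a and C4 then belong to an o-quinone methide, and C2(Me)2–C3 to a 2-methylpropenylsilane whose silicon stands in for the C3 hydroxyl. A single catalytic enantioselective hetero-Diels–Alder reaction thus closes the pyran ring, forms both skeletal bonds and sets the only stereocentre. Its precursors are 5-bromo-2-(hydroxymethyl)phenol, whose bromine later carries the C7 side chain, and dimethyl(2-methylprop-1-enyl)phenylsilane. Retentive C–Si oxidation, formylation and a phosphine-mediated olefination–isomerisation with a 3-arylmaleimide finish asperimide C.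

Key step: step 3

Assumption: the acid of step 3 is a confined imidodiphosphorimidate built from two homochiral 3,3'-bis(4-tert-butylphenyl)-1,1'-bi-2-naphthol units with an N-trifluoromethanesulfonyl group on each phosphorus; its sense of induction cannot be predicted with confidence, so whichever antipode gives (S)-8 is to be used.

**Route**

Step 1
Reactants: 1 4-bromo-2-hydroxybenzaldehyde
Product: 2 5-bromo-2-(hydroxymethyl)phenol
Conditions: NaBH4, MeOH, 0 °C
Reagents that add atoms: none
Why: Borohydride reduction of an aromatic aldehyde to the benzylic alcohol, which leaves the aryl bromide and the phenol untouched.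

Step 2
Reactants: 3 1-bromo-2-methylprop-1-ene; 4 chlorodimethylphenylsilane
Product: 6 dimethyl(2-methylprop-1-enyl)phenylsilane, via (2-methylprop-1-enyl)magnesium bromide 5 (not isolated)
Conditions: Mg, I2 (cat.), THF, reflux; then 4, 0 °C → rt
Reagents that add atoms: none
Why: Grignard formation from the vinylic bromide followed by substitution of chloride at silicon is the standard preparation of alkenylsilanes, and the gem-dimethyl alkene has no geometry to control.

Step 3
Reactants: 2 5-bromo-2-(hydroxymethyl)phenol; 6 dimethyl(2-methylprop-1-enyl)phenylsilane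
Product: 8 (S)-(7-bromo-2,2-dimethylchroman-3-yl)dimethyl(phenyl)silane, via 3-bromo-6-methylidenecyclohexa-2,4-dien-1-one 7 (not isolated)
Conditions: chiral imidodiphosphorimidate acid (5 mol%), 6 (3 equiv), 5 Å MS, CHCl3, 0 °C, 2 added slowly
Reagents that add atoms: none
Why: Proposed new method: the strong confined acid ionises the benzylic C–O bond of 2 (the cation is stabilised by the ortho oxygen much as in a p-methoxybenzyl system) to give methide 7 hydrogen-bonded in the chiral anion pocket, and the silicon-bearing carbon of 6 attacks the exocyclic CH2 of the heterodiene C4=C4a–C8a=O1, so that C3–C4 forms ahead of O1–C2 in an asynchronous inverse-electron-demand [4+2]. The closest known reaction type is the acid-catalysed hetero-Diels–Alder of in situ o-quinone methides with styrenes and trisubstituted alkenes, chiral phosphoric acid versions included, whereas neither a vinylsilane partner nor an unsubstituted methide has been used under enantiocontrol. The pyran ring closes within the cycloaddition itself, the oxygen capturing the developing tertiary, β-silyl-stabilised cation at CMe2 through a six-membered transition state (at the stepwise limit a six-ring oxygen trap of that cation). The methide CH2 becomes the C4 methylene and is not stereogenic, so the single new stereocentre C3 is decided by which face of the vinylsilane CH carbon bonds, that is by the catalyst covering one face of the bound methide and forcing the bulky PhMe2Si group into one (exo) orientation in the pocket. Regioselectivity (Si on C3, CMe2 on O1) is secured twice, by Markovnikov and by β-silicon stabilisation of the same cation. Ring closure over loss of silicon to the prenylphenol is favoured by the intramolecular oxygen trap, the hindered PhMe2Si group, the non-nucleophilic counter-anion and the sieves; slow addition of 2 limits self-condensation of the methide.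

Step 4
Reactants: 8 (S)-(7-bromo-2,2-dimethylchroman-3-yl)dimethyl(phenyl)silane
Product: 9 (S)-7-bromo-2,2-dimethylchroman-3-ol
Conditions: Hg(OAc)2, AcOOH, NaOAc, AcOH, rt
Reagents that add atoms: peracetic acid CC(=O)OO
Why: One-pot Fleming–Tamao oxidation, in which ipso-mercuridesilylation removes the phenyl group from silicon and the acetoxysilane then rearranges with peracid so that C3 migrates from Si to O with retention [(S)-8 gives (S)-9, Si and O both ranking first at C3]; buffered, fluoride-free and base-free conditions are chosen because silicon lies β to the ring aryloxy oxygen, so fluoride, alkoxide or strong acid would open the pyran by elimination.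

Step 5
Reactants: 9 (S)-7-bromo-2,2-dimethylchroman-3-ol
Product: 10 (S)-[(7-bromo-2,2-dimethylchroman-3-yl)oxy]triethylsilane
Conditions: TESOTf, 2,6-lutidine, CH2Cl2, 0 °C
Reagents that add atoms: triethylsilyl trifluoromethanesulfonate CC[Si](CC)(CC)OS(=O)(=O)C(F)(F)F
Why: O-silylation with a silyl triflate and a hindered pyridine base protects the neopentyl-type secondary alcohol without touching the C–O stereocentre or the aryl bromide.

Step 6
Reactants: 10 (S)-[(7-bromo-2,2-dimethylchroman-3-yl)oxy]triethylsilane
Product: 12 (S)-2,2-dimethyl-3-(triethylsilyloxy)chroman-7-carbaldehyde, via aryllithium 11 (not isolated)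
Conditions: n-BuLi, THF, −78 °C; DMF; then H2O
Reagents that add atoms: N,N-dimethylformamide CN(C)C=O
Why: Bromine–lithium exchange at −78 °C is faster than any attack on the silyl ether, and the aryllithium adds to DMF to give the aldehyde on hydrolysis (Bouveault formylation).

Step 7
Reactants: 13 maleimide
Product: 15 3-bromo-1H-pyrrole-2,5-dione, via trans-3,4-dibromopyrrolidine-2,5-dione 14 (not isolated)
Conditions: Br2, CHCl3, reflux; then Et3N, THF, 0 °C
Reagents that add atoms: bromine BrBr
Why: Anti-addition of bromine to the maleimide alkene followed by amine-induced dehydrobromination (E1cB through the acidic α-C–H) restores the conjugated alkene with one bromine.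

Step 8
Reactants: 15 3-bromo-1H-pyrrole-2,5-dione; 16 [4-(tert-butyldimethylsilyloxy)phenyl]boronic acid
Product: 17 3-[4-(tert-butyldimethylsilyloxy)phenyl]-1H-pyrrole-2,5-dione
Conditions: PdCl2(dppf) (3 mol%), K3PO4, THF/H2O, 40 °C (dppf = 1,1'-bis(diphenylphosphino)ferrocene)
Reagents that add atoms: none
Why: Suzuki–Miyaura coupling, in which the electron-poor vinylic C–Br bond adds easily to zerovalent palladium, so a mild phosphate base at 40 °C with a chelating phosphine should suffice and spare the imide (present as its potassium salt) and the aryl silyl ether.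

Step 9
Reactants: 12 (S)-2,2-dimethyl-3-(triethylsilyloxy)chroman-7-carbaldehyde; 17 3-[4-(tert-butyldimethylsilyloxy)phenyl]-1H-pyrrole-2,5-dione
Product: 20 3-{[(3S)-2,2-dimethyl-3-(triethylsilyloxy)chroman-7-yl]methyl}-4-[4-(tert-butyldimethylsilyloxy)phenyl]-1H-pyrrole-2,5-dione, via imide phosphorus ylide 18 (not isolated), via (E)-arylmethylidenesuccinimide 19 (not isolated)
Conditions: PPh3, THF, rt; 12, reflux; then Et3N, reflux
Reagents that add atoms: none
Why: PPh3 adds to the unsubstituted alkene carbon of 17 and proton transfer (shuttled by the imide N–H) gives the stabilised ylide, Wittig olefination with 12 gives the exocyclic (E)-alkene, and Et3N moves the double bond into the ring through the doubly activated C3–H to the tetrasubstituted maleimide conjugated with both carbonyls and the aryl group (Wittig olefination then base-mediated alkene isomerisation, as known for 3-substituted maleimides); the chroman stereocentre is remote and untouched.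

Step 10
Reactants: 20 3-{[(3S)-2,2-dimethyl-3-(triethylsilyloxy)chroman-7-yl]methyl}-4-[4-(tert-butyldimethylsilyloxy)phenyl]-1H-pyrrole-2,5-dione
Product: 21 asperimide C
Conditions: HF·pyridine, THF, 0 °C → rt
Reagents that add atoms: none
Why: Fluoride-driven cleavage of both Si–O bonds (silyl ether deprotection) under weakly acidic conditions should leave the maleimide, the tertiary aryl ether and the C3 stereocentre unchanged.

**Compound list**

1 | 4-bromo-2-hydroxybenzaldehyde | O=Cc1ccc(Br)cc1O | starting material
2 | 5-bromo-2-(hydroxymethyl)phenol | OCc1ccc(Br)cc1O | intermediate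
3 | 1-bromo-2-methylprop-1-ene | CC(C)=CBr | starting material
4 | chlorodimethylphenylsilane | C[Si](C)(Cl)c1ccccc1 | starting material
5 | (2-methylprop-1-enyl)magnesium bromide | CC(C)=C[Mg]Br | intermediate
6 | dimethyl(2-methylprop-1-enyl)phenylsilane | CC(C)=C[Si](C)(C)c1ccccc1 | intermediate
7 | 3-bromo-6-methylidenecyclohexa-2,4-dien-1-one | C=C1C=CC(Br)=CC1=O | intermediate
8 | (S)-(7-bromo-2,2-dimethylchroman-3-yl)dimethyl(phenyl)silane | CC1(C)Oc2cc(Br)ccc2C[C@@H]1[Si](C)(C)c3ccccc3 | intermediate
9 | (S)-7-bromo-2,2-dimethylchroman-3-ol | CC1(C)Oc2cc(Br)ccc2C[C@@H]1O | intermediate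
10 | (S)-[(7-bromo-2,2-dimethylchroman-3-yl)oxy]triethylsilane | CC1(C)Oc2cc(Br)ccc2C[C@@H]1O[Si](CC)(CC)CC | intermediate
11 | (S)-7-lithio-2,2-dimethyl-3-(triethylsilyloxy)chroman | CC1(C)Oc2cc([Li])ccc2C[C@@H]1O[Si](CC)(CC)CC | intermediate
12 | (S)-2,2-dimethyl-3-(triethylsilyloxy)chroman-7-carbaldehyde | CC1(C)Oc2cc(C=O)ccc2C[C@@H]1O[Si](CC)(CC)CC | intermediate
13 | maleimide (1H-pyrrole-2,5-dione) | O=C1C=CC(=O)N1 | starting material
14 | trans-3,4-dibromopyrrolidine-2,5-dione (racemic, one enantiomer drawn) | O=C1NC(=O)[C@@H](Br)[C@@H]1Br | intermediate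
15 | 3-bromo-1H-pyrrole-2,5-dione | O=C1NC(=O)C(Br)=C1 | intermediate
16 | [4-(tert-butyldimethylsilyloxy)phenyl]boronic acid | CC(C)(C)[Si](C)(C)Oc1ccc(B(O)O)cc1 | starting material
17 | 3-[4-(tert-butyldimethylsilyloxy)phenyl]-1H-pyrrole-2,5-dione | CC(C)(C)[Si](C)(C)Oc1ccc(cc1)C2=CC(=O)NC2=O | intermediate
18 | 3-[4-(tert-butyldimethylsilyloxy)phenyl]-4-(triphenylphosphoranylidene)pyrrolidine-2,5-dione (C3 unassigned) | CC(C)(C)[Si](C)(C)Oc1ccc(cc1)C2C(=O)NC(=O)C2=P(c3ccccc3)(c4ccccc4)c5ccccc5 | intermediate
19 | (E)-3-[4-(tert-butyldimethylsilyloxy)phenyl]-4-{[(3S)-2,2-dimethyl-3-(triethylsilyloxy)chroman-7-yl]methylidene}pyrrolidine-2,5-dione (epimers at the imide C3) | CC1(C)Oc2cc(/C=C3/C(=O)NC(=O)C3c4ccc(O[Si](C)(C)C(C)(C)C)cc4)ccc2C[C@@H]1O[Si](CC)(CC)CC | intermediate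
20 | 3-{[(3S)-2,2-dimethyl-3-(triethylsilyloxy)chroman-7-yl]methyl}-4-[4-(tert-butyldimethylsilyloxy)phenyl]-1H-pyrrole-2,5-dione | CC1(C)Oc2cc(CC3=C(c4ccc(O[Si](C)(C)C(C)(C)C)cc4)C(=O)NC3=O)ccc2C[C@@H]1O[Si](CC)(CC)CC | intermediate
21 | asperimide C, 3-{[(3S)-3-hydroxy-2,2-dimethylchroman-7-yl]methyl}-4-(4-hydroxyphenyl)-1H-pyrrole-2,5-dione | CC1(C)Oc2cc(CC3=C(c4ccc(O)cc4)C(=O)NC3=O)ccc2C[C@@H]1O | target

**Step count**

Total: 10 steps. Longest linear sequence: 7 steps (steps 1, 3, 4, 5, 6, 9, 10).

**Steps most likely to fail**

Step 3. The primary benzylic alcohol may ionise too slowly, the vinylsilane may lose silicon (protodesilylation, or desilylation after C–C bond formation) faster than the ring closes, the methide may self-condense, or the catalyst may discriminate poorly between the two faces of the vinylsilane. The fallback uses known chemistry, sets out from 1 and the Grignard reagent 5, and returns at 9. Addition of 5 (2.2 equiv, THF, 0 °C) to 1 should give 5-bromo-2-(1-hydroxy-3-methylbut-2-en-1-yl)phenol F1. Warming F1 with catalytic TsOH in toluene should cause dehydration and oxa-6π ring closure to 7-bromo-2,2-dimethyl-2H-chromene F2. Jacobsen–Katsuki epoxidation (NaOCl, 4-phenylpyridine N-oxide, CH2Cl2, 0 °C) would follow, using the N,N'-bis(3,5-di-tert-butylsalicylidene)cyclohexane-1,2-diamine chloride complex of trivalent manganese. The antipode is chosen that gives (3S,4S)-7-bromo-3,4-epoxy-2,2-dimethylchroman F3, expected to be the (S,S)-complex by analogy with other 2,2-dimethylchromenes. LiAlH4 in THF at 0 °C should then deliver hydride to the benzylic C4 and leave the C3–O bond intact, giving 9.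

Step 4. The pyran ring may open by loss of silicon together with the β-aryloxy oxygen (Peterson-type elimination), or the mercury salt may attack the electron-rich ring instead of the phenylsilane. The fallback sets out from 8 and returns at 9; it gives up the stereocentre of step 3 and restores it by epoxidation. Deliberate fluoride-induced elimination (TBAF, THF) converts 8 into 5-bromo-2-(3-methylbut-2-en-1-yl)phenol F4. Oxidative cyclisation of F4 with DDQ in refluxing benzene, a known reaction of o-prenylphenols, gives chromene F2. Asymmetric epoxidation to F3 and hydride opening as described under step 3 then give 9.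

Step 9. The α-branched stabilised ylide may olefinate the aldehyde sluggishly, the phosphine may oligomerise the maleimide, or double-bond migration into the ring may stop short. The fallback builds the maleimide ring last; it sets out from 12 and returns at 21. Wittig reaction of 12 with (carbamoylmethylene)triphenylphosphorane gives (E)-3-[(3S)-2,2-dimethyl-3-(triethylsilyloxy)chroman-7-yl]prop-2-enamide F5, and hydrogenation (H2, Pd/C, EtOAc) gives 3-[(3S)-2,2-dimethyl-3-(triethylsilyloxy)chroman-7-yl]propanamide F6. The partner methyl 2-oxo-2-[4-(triisopropylsilyloxy)phenyl]acetate F7 is made from methyl 2-(4-hydroxyphenyl)-2-oxoacetate with i-Pr3SiCl and imidazole. Condensation of F6 with F7 under KOt-Bu in THF (glyoxylate ester–amide maleimide synthesis) gives 3-{[(3S)-2,2-dimethyl-3-(triethylsilyloxy)chroman-7-yl]methyl}-4-[4-(triisopropylsilyloxy)phenyl]-1H-pyrrole-2,5-dione F8. Desilylation of F8 under the conditions of step 10 gives 21.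

**Further compounds**

F1 | step 3 | 5-bromo-2-(1-hydroxy-3-methylbut-2-en-1-yl)phenol (racemic) | CC(C)=CC(O)c1ccc(Br)cc1O
F2 | step 3 | 7-bromo-2,2-dimethyl-2H-chromene | CC1(C)C=Cc2ccc(Br)cc2O1
F3 | step 3 | (3S,4S)-7-bromo-3,4-epoxy-2,2-dimethylchroman | CC1(C)Oc2cc(Br)ccc2[C@@H]3O[C@H]13
F4 | step 4 | 5-bromo-2-(3-methylbut-2-en-1-yl)phenol | CC(C)=CCc1ccc(Br)cc1O
F5 | step 9 | (E)-3-[(3S)-2,2-dimethyl-3-(triethylsilyloxy)chroman-7-yl]prop-2-enamide | CC1(C)Oc2cc(/C=C/C(N)=O)ccc2C[C@@H]1O[Si](CC)(CC)CC
F6 | step 9 | 3-[(3S)-2,2-dimethyl-3-(triethylsilyloxy)chroman-7-yl]propanamide | CC1(C)Oc2cc(CCC(N)=O)ccc2C[C@@H]1O[Si](CC)(CC)CC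
F7 | step 9 | methyl 2-oxo-2-[4-(triisopropylsilyloxy)phenyl]acetate | COC(=O)C(=O)c1ccc(O[Si](C(C)C)(C(C)C)C(C)C)cc1
F8 | step 9 | 3-{[(3S)-2,2-dimethyl-3-(triethylsilyloxy)chroman-7-yl]methyl}-4-[4-(triisopropylsilyloxy)phenyl]-1H-pyrrole-2,5-dione | CC1(C)Oc2cc(CC3=C(c4ccc(O[Si](C(C)C)(C(C)C)C(C)C)cc4)C(=O)NC3=O)ccc2C[C@@H]1O[Si](CC)(CC)CC
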